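**Plan** (locants: lactone ring O1, C2(=O), C3–C6; side chain C1′–C15′ counted from C6)
1. Retrosynthesis: the C3=C4 unsaturation is traced to a 3-phenylthio δ-lactone, and the ring is then cut at C3–C4 and O1–C6 together: O1–C2–C3 becomes the dianion of (phenylthio)acetic acid, C4–C5–C6 a 1,3-dielectrophile. The chain is cut further at C5–C6 and C1′–C2′ (allylations) and C4′–C5′ (aldol), back to decanal.
2. Enabling feature: C4 and C6 of the dihydropyranone ring are 1,3-related, one primary and one secondary, so a 1,3-diol locked as a six-membered cyclic sulfate (1,3,2-dioxathiane 2,2-dioxide) takes the carbanion at C4 and then the carboxylate oxygen at C6.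
3. Forward order: linear chain growth from decanal to the open-chain C4–C15′ pentaol derivative; cyclic sulfate; 3+3 annulation closes the only ring; sulfoxide elimination gives C3=C4; global deprotection.
4. Stereochemistry: C6′, C2′ and C6 come from Ti(OiPr)4/(R)-BINOL catalysis (Re-face additions), C4′ from substrate-directed syn reduction. The annulation inverts C6, so the all-syn chain gives the 6,2′-anti, 2′,4′,6′-syn target.

Key step: step 11

Assumption: the Ti(OiPr)4/(R)-BINOL catalyst is taken to direct both the allylstannane and the silyl dienolate to the Re face of unbranched aldehydes (the sense of the Keck allylation); should the aldol of step 1 show the opposite sense, (S)-BINOL would be used there.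

Step 1
Reactants: 1 decanal; 2 1-methoxy-1,3-bis(trimethylsilyloxy)buta-1,3-diene
Product: 4 methyl (5S)-5-hydroxy-3-oxotetradecanoate, via bis-silyl aldol adduct 3 (not isolated)
Conditions: Ti(OiPr)4 (10 mol %), (R)-BINOL (10 mol %), 4 Å MS, THF, −78 °C to rt; then CF3CO2H, 0 °C
Reagents that add atoms: none
Why: Catalytic asymmetric vinylogous Mukaiyama aldol addition of the silyl dienolate through its terminal carbon should give the δ-hydroxy-β-keto ester after desilylation, with C6′ (S) set by catalyst-controlled Re-face attack on decanal.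

Step 2
Reactants: 4 methyl (5S)-5-hydroxy-3-oxotetradecanoate
Product: 6 methyl (3S,5S)-3,5-dihydroxytetradecanoate, via diethylboron chelate 5 (not isolated)
Conditions: Et2BOMe, THF/MeOH (4:1), −78 °C; then NaBH4, −78 °C; MeOH co-evaporation
Reagents that add atoms: none
Why: Narasaka–Prasad reduction, in which external hydride attacks the six-membered boron chelate from the face that leads to the 1,3-syn diol, so that C4′ (S) is set by C6′.

Step 3
Reactants: 6 methyl (3S,5S)-3,5-dihydroxytetradecanoate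
Product: 7 methyl 2-[(4S,6S)-2,2-dimethyl-6-nonyl-1,3-dioxan-4-yl]acetate
Conditions: Me2C(OMe)2, PPTS (cat.), CH2Cl2, rt
Reagents that add atoms: 2,2-dimethoxypropane, COC(C)(C)OC
Why: Acid-catalysed transketalisation should lock the syn-1,3-diol as its acetonide (both substituents equatorial), which protects the C4′ and C6′ oxygens until the last step.

Step 4
Reactants: 7 methyl 2-[(4S,6S)-2,2-dimethyl-6-nonyl-1,3-dioxan-4-yl]acetate
Product: 8 2-[(4S,6S)-2,2-dimethyl-6-nonyl-1,3-dioxan-4-yl]acetaldehyde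
Conditions: iBu2AlH (1.1 equiv), CH2Cl2, −78 °C; aq. sodium potassium tartrate
Reagents that add atoms: none
Why: Low-temperature half-reduction of the methyl ester should stop at the aluminium hemiacetal, which releases the aldehyde on work-up without touching a stereocentre.

Step 5
Reactants: 8 2-[(4S,6S)-2,2-dimethyl-6-nonyl-1,3-dioxan-4-yl]acetaldehyde
Product: 9 (2R)-1-[(4R,6S)-2,2-dimethyl-6-nonyl-1,3-dioxan-4-yl]pent-4-en-2-ol
Conditions: allylSnBu3, Ti(OiPr)4 (10 mol %), (R)-BINOL (20 mol %), 4 Å MS, CH2Cl2, −20 °C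
Reagents that add atoms: allyltributylstannane, C=CC[Sn](CCCC)(CCCC)CCCC
Why: Keck asymmetric allylation, in which the chiral titanium catalyst should deliver the allyl group to the Re face under reagent control and so set C2′ syn to C4′.

Step 6
Reactants: 9 (2R)-1-[(4R,6S)-2,2-dimethyl-6-nonyl-1,3-dioxan-4-yl]pent-4-en-2-ol
Product: 10 tert-butyl{[(2R)-1-[(4S,6S)-2,2-dimethyl-6-nonyl-1,3-dioxan-4-yl]pent-4-en-2-yl]oxy}dimethylsilane
Conditions: TBSOTf, 2,6-lutidine, CH2Cl2, −78 to 0 °C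
Reagents that add atoms: tert-butyldimethylsilyl trifluoromethanesulfonate, CC(C)(C)[Si](C)(C)OS(=O)(=O)C(F)(F)F
Why: Standard silylation of the secondary alcohol masks the C2′ oxygen so that it cannot compete as a nucleophile in step 11, and the buffered conditions leave the acetonide intact.

Step 7
Reactants: 10 tert-butyl{[(2R)-1-[(4S,6S)-2,2-dimethyl-6-nonyl-1,3-dioxan-4-yl]pent-4-en-2-yl]oxy}dimethylsilane
Product: 12 (3S)-3-[(tert-butyldimethylsilyl)oxy]-4-[(4S,6S)-2,2-dimethyl-6-nonyl-1,3-dioxan-4-yl]butanal, via secondary ozonide 11 (not isolated)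
Conditions: O3, CH2Cl2, −78 °C; then PPh3, −78 °C to rt
Reagents that add atoms: ozone, [O-][O+]=O
Why: Ozonolysis of the terminal alkene with reductive work-up excises one carbon and reveals the C6 aldehyde, the silyl ether and acetonide being inert to ozone.

Step 8
Reactants: 12 (3S)-3-[(tert-butyldimethylsilyl)oxy]-4-[(4S,6S)-2,2-dimethyl-6-nonyl-1,3-dioxan-4-yl]butanal
Product: 13 (4R,6R)-6-[(tert-butyldimethylsilyl)oxy]-7-[(4S,6S)-2,2-dimethyl-6-nonyl-1,3-dioxan-4-yl]hept-1-en-4-ol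
Conditions: allylSnBu3, Ti(OiPr)4 (10 mol %), (R)-BINOL (20 mol %), 4 Å MS, CH2Cl2, −20 °C
Reagents that add atoms: allyltributylstannane, C=CC[Sn](CCCC)(CCCC)CCCC
Why: A second Keck asymmetric allylation with the same catalyst antipode (Re-face attack) should set C6 as the (R)-carbinol syn to C2′, that is the C6 epimer of the target, as the inversion in step 11 requires.

Step 9
Reactants: 13 (4R,6R)-6-[(tert-butyldimethylsilyl)oxy]-7-[(4S,6S)-2,2-dimethyl-6-nonyl-1,3-dioxan-4-yl]hept-1-en-4-ol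
Product: 15 (3R,5R)-5-[(tert-butyldimethylsilyl)oxy]-6-[(4S,6S)-2,2-dimethyl-6-nonyl-1,3-dioxan-4-yl]hexane-1,3-diol, via secondary ozonide 14 (not isolated)
Conditions: O3, CH2Cl2, −78 °C; then NaBH4, MeOH, −78 °C to rt
Reagents that add atoms: ozone, [O-][O+]=O
Why: Ozonolysis with in situ borohydride reduction of the ozonide turns the allyl group into the 2-hydroxyethyl unit (C5–C4) and gives the primary/secondary 1,3-diol without affecting a stereocentre.

Step 10
Reactants: 15 (3R,5R)-5-[(tert-butyldimethylsilyl)oxy]-6-[(4S,6S)-2,2-dimethyl-6-nonyl-1,3-dioxan-4-yl]hexane-1,3-diol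
Product: 17 (4R)-4-[(2S)-2-[(tert-butyldimethylsilyl)oxy]-3-[(4S,6S)-2,2-dimethyl-6-nonyl-1,3-dioxan-4-yl]propyl]-1,3,2-dioxathiane 2,2-dioxide, via cyclic sulfite 16 (not isolated)
Conditions: SOCl2, Et3N, CH2Cl2, 0 °C; then RuCl3·3H2O (cat.), NaIO4, MeCN/H2O, 0 °C
Reagents that add atoms: thionyl chloride, O=S(Cl)Cl; sodium periodate, [Na+].[O-]I(=O)(=O)=O
Why: Cyclic sulfite formation and RuO4-catalysed oxidation to the cyclic sulfate activate C4 and C6 at once with retention at C6, since no C–O bond is broken.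

Step 11
Reactants: 17 (4R)-4-[(2S)-2-[(tert-butyldimethylsilyl)oxy]-3-[(4S,6S)-2,2-dimethyl-6-nonyl-1,3-dioxan-4-yl]propyl]-1,3,2-dioxathiane 2,2-dioxide; 18 2-(phenylsulfanyl)acetic acid
Product: 21 (6S)-6-[(2S)-2-[(tert-butyldimethylsilyl)oxy]-3-[(4S,6S)-2,2-dimethyl-6-nonyl-1,3-dioxan-4-yl]propyl]-3-(phenylsulfanyl)oxan-2-one, via dilithio dianion 19 (not isolated), via open-chain sulfate carboxylate 20 (not isolated)
Conditions: 18, LiN(iPr)2 (2.1 equiv), THF, 0 °C; then 17, −78 to 0 °C; then DMPU, 60 °C; aq. NaHCO3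
Reagents that add atoms: none
Why: Proposed new method: dianion 19 should open cyclic sulfate 17 by SN2 attack at the unhindered primary C4 (forming C3–C4; closest known reaction type: ring opening of cyclic sulfates by enolates and carboxylic acid dianions) to give 20, whose tethered carboxylate then displaces the secondary alkyl sulfate at C6 on warming in THF/DMPU (forming O1–C6, loss of Li2SO4), just as the sulfate monoester serves as second leaving group in the known double displacements of cyclic sulfates by malonate (cyclopropanes) and primary amines (aziridines). The lactone ring closes in a 6-exo-tet mode. C6 is set by stereospecific inversion of the (R)-carbinol carbon of 17, which converts the 6,2′-syn chain into the 6,2′-anti target, while C3 forms as an epimer mixture that step 12 erases. The step needs C-alkylation before O-alkylation and attack at the primary before the secondary carbon, which the far higher nucleophilicity of the carbanion and the steric bias of the 1,3,2-dioxathiane ring secure. Only the six-membered closure at C6 is open to the carboxylate, and the silyl ether at C2′ keeps that oxygen from competing. Uncyclised 20 stays in the aqueous phase on neutral work-up, so no retentive hydrolysis–lactonisation path can contaminate 21.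

Step 12
Reactants: 21 (6S)-6-[(2S)-2-[(tert-butyldimethylsilyl)oxy]-3-[(4S,6S)-2,2-dimethyl-6-nonyl-1,3-dioxan-4-yl]propyl]-3-(phenylsulfanyl)oxan-2-one
Product: 23 (6S)-6-[(2S)-2-[(tert-butyldimethylsilyl)oxy]-3-[(4S,6S)-2,2-dimethyl-6-nonyl-1,3-dioxan-4-yl]propyl]-5,6-dihydro-2H-pyran-2-one, via sulfoxide 22 (not isolated)
Conditions: mCPBA (1.0 equiv), CH2Cl2, −78 °C; then CaCO3, toluene, 110 °C
Reagents that add atoms: none
Why: Sulfide oxidation followed by thermal syn elimination of benzenesulfenic acid (sulfoxide pyrolysis) should introduce the C3=C4 double bond, since only C4 carries β-hydrogens and the ring enforces the cis olefin.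

Step 13
Reactants: 23 (6S)-6-[(2S)-2-[(tert-butyldimethylsilyl)oxy]-3-[(4S,6S)-2,2-dimethyl-6-nonyl-1,3-dioxan-4-yl]propyl]-5,6-dihydro-2H-pyran-2-one
Product: 24 (6S)-6-[(2S,4S,6S)-2,4,6-trihydroxypentadecyl]-5,6-dihydro-2H-pyran-2-one
Conditions: 48% aq. HF, MeCN, 0 °C to rt
Reagents that add atoms: none
Why: Aqueous HF should cleave the silyl ether and hydrolyse the acetonide in one operation, and the 6,2′-anti arrangement should disfavour conjugate addition of the C2′ hydroxyl to C4 because the bicyclic adduct would need the C3′ chain axial.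

**Compound list**
1 | decanal | CCCCCCCCCC=O | starting material
2 | 1-methoxy-1,3-bis(trimethylsilyloxy)buta-1,3-diene | COC(O[Si](C)(C)C)=CC(=C)O[Si](C)(C)C | starting material
3 | methyl (5S)-3,5-bis(trimethylsilyloxy)tetradec-2-enoate | CCCCCCCCC[C@H](O[Si](C)(C)C)CC(O[Si](C)(C)C)=CC(=O)OC | intermediate (not isolated)
4 | methyl (5S)-5-hydroxy-3-oxotetradecanoate | CCCCCCCCC[C@H](O)CC(=O)CC(=O)OC | intermediate
5 | methyl (5S)-5-[(diethylboranyl)oxy]-3-oxotetradecanoate (boron chelate) | CCCCCCCCC[C@H](OB(CC)CC)CC(=O)CC(=O)OC | intermediate (not isolated)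
6 | methyl (3S,5S)-3,5-dihydroxytetradecanoate | CCCCCCCCC[C@H](O)C[C@H](O)CC(=O)OC | intermediate
7 | methyl 2-[(4S,6S)-2,2-dimethyl-6-nonyl-1,3-dioxan-4-yl]acetate | CCCCCCCCC[C@H]1C[C@@H](CC(=O)OC)OC(C)(C)O1 | intermediate
8 | 2-[(4S,6S)-2,2-dimethyl-6-nonyl-1,3-dioxan-4-yl]acetaldehyde | CCCCCCCCC[C@H]1C[C@@H](CC=O)OC(C)(C)O1 | intermediate
9 | (2R)-1-[(4R,6S)-2,2-dimethyl-6-nonyl-1,3-dioxan-4-yl]pent-4-en-2-ol | CCCCCCCCC[C@H]1C[C@@H](C[C@H](O)CC=C)OC(C)(C)O1 | intermediate
10 | tert-butyl{[(2R)-1-[(4S,6S)-2,2-dimethyl-6-nonyl-1,3-dioxan-4-yl]pent-4-en-2-yl]oxy}dimethylsilane | CCCCCCCCC[C@H]1C[C@@H](C[C@H](O[Si](C)(C)C(C)(C)C)CC=C)OC(C)(C)O1 | intermediate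
11 | 3-[(2S)-2-[(tert-butyldimethylsilyl)oxy]-3-[(4S,6S)-2,2-dimethyl-6-nonyl-1,3-dioxan-4-yl]propyl]-1,2,4-trioxolane (epimers at the trioxolane carbon) | CCCCCCCCC[C@H]1C[C@@H](C[C@H](O[Si](C)(C)C(C)(C)C)CC2OCOO2)OC(C)(C)O1 | intermediate (not isolated)
12 | (3S)-3-[(tert-butyldimethylsilyl)oxy]-4-[(4S,6S)-2,2-dimethyl-6-nonyl-1,3-dioxan-4-yl]butanal | CCCCCCCCC[C@H]1C[C@@H](C[C@H](O[Si](C)(C)C(C)(C)C)CC=O)OC(C)(C)O1 | intermediate
13 | (4R,6R)-6-[(tert-butyldimethylsilyl)oxy]-7-[(4S,6S)-2,2-dimethyl-6-nonyl-1,3-dioxan-4-yl]hept-1-en-4-ol | CCCCCCCCC[C@H]1C[C@@H](C[C@H](O[Si](C)(C)C(C)(C)C)C[C@H](O)CC=C)OC(C)(C)O1 | intermediate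
14 | (2S,4R)-4-[(tert-butyldimethylsilyl)oxy]-5-[(4S,6S)-2,2-dimethyl-6-nonyl-1,3-dioxan-4-yl]-1-(1,2,4-trioxolan-3-yl)pentan-2-ol (epimers at the trioxolane carbon) | CCCCCCCCC[C@H]1C[C@@H](C[C@H](O[Si](C)(C)C(C)(C)C)C[C@H](O)CC2OCOO2)OC(C)(C)O1 | intermediate (not isolated)
15 | (3R,5R)-5-[(tert-butyldimethylsilyl)oxy]-6-[(4S,6S)-2,2-dimethyl-6-nonyl-1,3-dioxan-4-yl]hexane-1,3-diol | CCCCCCCCC[C@H]1C[C@@H](C[C@H](O[Si](C)(C)C(C)(C)C)C[C@H](O)CCO)OC(C)(C)O1 | intermediate
16 | (4R)-4-[(2S)-2-[(tert-butyldimethylsilyl)oxy]-3-[(4S,6S)-2,2-dimethyl-6-nonyl-1,3-dioxan-4-yl]propyl]-1,3,2-dioxathiane 2-oxide (epimers at sulfur) | CCCCCCCCC[C@H]1C[C@@H](C[C@H](O[Si](C)(C)C(C)(C)C)C[C@H]2CCOS(=O)O2)OC(C)(C)O1 | intermediate (not isolated)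
17 | (4R)-4-[(2S)-2-[(tert-butyldimethylsilyl)oxy]-3-[(4S,6S)-2,2-dimethyl-6-nonyl-1,3-dioxan-4-yl]propyl]-1,3,2-dioxathiane 2,2-dioxide | CCCCCCCCC[C@H]1C[C@@H](C[C@H](O[Si](C)(C)C(C)(C)C)C[C@H]2CCOS(=O)(=O)O2)OC(C)(C)O1 | intermediate
18 | 2-(phenylsulfanyl)acetic acid [(phenylthio)acetic acid] | OC(=O)CSc1ccccc1 | starting material
19 | dilithium 2-(phenylsulfanyl)acetate-2-ide (dianion of 18) | [Li+].[Li+].[O-]C(=O)[CH-]Sc1ccccc1 | intermediate (not isolated)
20 | dilithium (5R,7S)-7-[(tert-butyldimethylsilyl)oxy]-8-[(4S,6S)-2,2-dimethyl-6-nonyl-1,3-dioxan-4-yl]-2-(phenylsulfanyl)-5-(sulfonatooxy)octanoate (epimers at C2) | [Li+].[Li+].CCCCCCCCC[C@H]1C[C@@H](C[C@H](O[Si](C)(C)C(C)(C)C)C[C@H](OS(=O)(=O)[O-])CCC(Sc2ccccc2)C(=O)[O-])OC(C)(C)O1 | intermediate (not isolated)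
21 | (6S)-6-[(2S)-2-[(tert-butyldimethylsilyl)oxy]-3-[(4S,6S)-2,2-dimethyl-6-nonyl-1,3-dioxan-4-yl]propyl]-3-(phenylsulfanyl)oxan-2-one (epimers at C3) | CCCCCCCCC[C@H]1C[C@@H](C[C@H](O[Si](C)(C)C(C)(C)C)C[C@@H]2CCC(Sc3ccccc3)C(=O)O2)OC(C)(C)O1 | intermediate
22 | (6S)-6-[(2S)-2-[(tert-butyldimethylsilyl)oxy]-3-[(4S,6S)-2,2-dimethyl-6-nonyl-1,3-dioxan-4-yl]propyl]-3-(phenylsulfinyl)oxan-2-one (diastereomer mixture) | CCCCCCCCC[C@H]1C[C@@H](C[C@H](O[Si](C)(C)C(C)(C)C)C[C@@H]2CCC(S(=O)c3ccccc3)C(=O)O2)OC(C)(C)O1 | intermediate (not isolated)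
23 | (6S)-6-[(2S)-2-[(tert-butyldimethylsilyl)oxy]-3-[(4S,6S)-2,2-dimethyl-6-nonyl-1,3-dioxan-4-yl]propyl]-5,6-dihydro-2H-pyran-2-one | CCCCCCCCC[C@H]1C[C@@H](C[C@H](O[Si](C)(C)C(C)(C)C)C[C@@H]2CC=CC(=O)O2)OC(C)(C)O1 | intermediate
24 | (6S)-6-[(2S,4S,6S)-2,4,6-trihydroxypentadecyl]-5,6-dihydro-2H-pyran-2-one | CCCCCCCCC[C@H](O)C[C@H](O)C[C@H](O)C[C@@H]1CC=CC(=O)O1 | target

Total step count: 13. Longest linear sequence: 13 steps (decanal 1 to target 24).

**Steps most likely to fail**

Step 11 (the proposed new method): the carboxylate may fail to displace the alkyl sulfate monoanion, a modest leaving group, or the dianion may act as a base and cause elimination, so that the ring does not close. The fallback sets out from diol 15. Both hydroxyls are converted into tosylates (TsCl, DMAP, pyridine) to give (3R,5S)-5-[(tert-butyldimethylsilyl)oxy]-6-[(4S,6S)-2,2-dimethyl-6-nonyl-1,3-dioxan-4-yl]hexane-1,3-diyl bis(4-methylbenzenesulfonate) F1. Dianion 19 then alkylates at the primary tosylate, and on warming in THF/DMPU the carboxylate displaces the secondary tosylate with inversion; both events are known for carboxylic acid dianions and 1,3-dielectrophiles. The fallback comes back to the route at lactone 21.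

Step 1: the enantioface selectivity of the titanium-catalysed dienolate addition may be insufficient with an unbranched aliphatic aldehyde, and the absolute configuration of the whole chain depends on it. The fallback sets out from decanal 1. Keck allylation (allylSnBu3, Ti(OiPr)4, (R)-BINOL) gives (4S)-tridec-1-en-4-ol F2. Cross-metathesis with methyl acrylate (second-generation Hoveyda–Grubbs catalyst) gives methyl (2E,5S)-5-hydroxytetradec-2-enoate F3. Benzaldehyde hemiacetal formation and intramolecular oxa-Michael addition (PhCHO, KOtBu, THF, 0 °C) set C4′ under thermodynamic control in the all-equatorial acetal methyl 2-[(2S,4S,6S)-6-nonyl-2-phenyl-1,3-dioxan-4-yl]acetate F4. Hydrogenolysis (H2, Pd(OH)2/C, EtOAc) comes back to the route at diol ester 6.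

Step 13: during acid deprotection the freed C2′ hydroxyl or water may add to the enoate, or the lactone may open, before the acetonide is fully cleaved. The fallback sets out from sulfide lactone 21. The silyl ether and the acetonide are removed first (48% aq. HF, MeCN), while no Michael acceptor is present, to give (6S)-3-(phenylsulfanyl)-6-[(2S,4S,6S)-2,4,6-trihydroxypentadecyl]oxan-2-one F5. Oxidation with mCPBA gives (6S)-3-(phenylsulfinyl)-6-[(2S,4S,6S)-2,4,6-trihydroxypentadecyl]oxan-2-one F6, and thermal elimination (CaCO3, toluene, 110 °C) comes back to the route at target 24.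

Further compounds
F1 | step 11 | (3R,5S)-5-[(tert-butyldimethylsilyl)oxy]-6-[(4S,6S)-2,2-dimethyl-6-nonyl-1,3-dioxan-4-yl]hexane-1,3-diyl bis(4-methylbenzenesulfonate) | CCCCCCCCC[C@H]1C[C@@H](C[C@H](O[Si](C)(C)C(C)(C)C)C[C@H](OS(=O)(=O)c2ccc(C)cc2)CCOS(=O)(=O)c2ccc(C)cc2)OC(C)(C)O1
F2 | step 1 | (4S)-tridec-1-en-4-ol | CCCCCCCCC[C@H](O)CC=C
F3 | step 1 | methyl (2E,5S)-5-hydroxytetradec-2-enoate | CCCCCCCCC[C@H](O)C/C=C/C(=O)OC
F4 | step 1 | methyl 2-[(2S,4S,6S)-6-nonyl-2-phenyl-1,3-dioxan-4-yl]acetate | CCCCCCCCC[C@H]1C[C@@H](CC(=O)OC)O[C@@H](c2ccccc2)O1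
F5 | step 13 | (6S)-3-(phenylsulfanyl)-6-[(2S,4S,6S)-2,4,6-trihydroxypentadecyl]oxan-2-one | CCCCCCCCC[C@H](O)C[C@H](O)C[C@H](O)C[C@@H]1CCC(Sc2ccccc2)C(=O)O1
F6 | step 13 | (6S)-3-(phenylsulfinyl)-6-[(2S,4S,6S)-2,4,6-trihydroxypentadecyl]oxan-2-one | CCCCCCCCC[C@H](O)C[C@H](O)C[C@H](O)C[C@@H]1CCC(S(=O)c2ccccc2)C(=O)O1
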